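I decide to read these flasks by one number, and to test afterwards whether one is enough.

| flask | electrophile | nucleophile | free base | remark | time |
|---|---|---|---|---|---|
| elm | 0.059 M | 0.040 M | 0.040 M | run made earlier |  |
| alder | 0.13 M | 0.040 M | 0.040 M | run made earlier |  |
| cedar | 0.050 M | 0.040 M | 0.063 M | run made earlier |  |
| Sunday's | 0.050 M | 0.0400 M | 0.0400 M |  | 6.0 min |
| Monday's | 0.10 M | 0.0400 M | 0.0600 M |  | 6.0 min |

| run | time / min | product / % | electrophile / % |
|---|---|---|---|
| elm | 0.667 | 37.0 | 63.2 |
| elm | 1.33 | 43.3 | 56.7 |
| elm | 2.00 | 47.7 | 52.7 |
| elm | 2.50 | 49.3 | 49.7 |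
| elm | 3.00 | 53.2 | 47.6 |
| elm | 4.00 | 55.3 | 44.0 |
| alder | 0.667 | 18.8 | 80.6 |
| alder | 1.33 | 23.4 | 77.8 |
| alder | 2.00 | 25.1 | 74.0 |
| alder | 2.50 | 26.9 | 73.4 |
| alder | 3.00 | 27.5 | 73.0 |
| alder | 4.00 | 29.5 | 71.4 |
| cedar | 0.333 | 39.2 | 60.5 |
| cedar | 0.667 | 43.4 | 56.3 |
| cedar | 1.33 | 50.6 | 49.4 |
| cedar | 2.00 | 56.4 | 43.9 |
| cedar | 4.00 | 66.8 | 32.7 |

(readings scatter by 0.5 percentage points)

- what is said of product includes idle adduct
- steps that have been proposed: electrophile + nucleophile -> acid set free + product; nucleophile + acid set free <-> protonated nucleophile; acid set free + free base <-> salt of the base; nucleophile + product <-> idle adduct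

1. the winner by amount of product, in percent of the electrophile charged; "neither" if no more than 2 percentage points parts them (Sunday's / Monday's / neither)
2. how much product is there at the end, in percent of the electrophile charged: Sunday's
3. how much product is there at the end, in percent of the electrophile charged: Monday's

The number is the ceiling, 80.0% for Sunday's flask: charged nucleophile over charged electrophile, the percent of the electrophile charged that is product once the nucleophile charged has passed through the first step, which spends one nucleophile per product. Below 100% it marks the nucleophile as the limiting reagent. For Monday's flask it is 40.0%, half of Sunday's.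

Is that enough? Not for the time. After 4.00 min the alder run stands at 29.5% under a ceiling of 30.8%, while the elm run stands at 55.3% under 67.8%. So the ceiling bounds both of these runs, and how near a run stands at a given time is a second matter. I scale Sunday's flask by the share of its ceiling that elm reached, which gives 65.3%, and Monday's flask by alder's share, which gives 38.3%. Both flasks get 6.0 min, later than the last reading of those runs, so I expect a little more in each, and Sunday's ahead.

The forecast also names Sunday's, with 68% for that flask, above my figure, and 38.5% for Monday's flask, and says “Sunday wins in percent terms, because its charge is half as large”.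

The winner is Sunday's, at 68.3%. Monday's flask gives 39.9%.

    electrophile + nucleophile → acid set free + product (k = 16.6 M⁻¹ s⁻¹)
    nucleophile + acid set free ⇌ protonated nucleophile, settled at all times (K = 2.17 × 10⁵ M⁻¹)
    acid set free + free base ⇌ salt of the base (K = 1.40 × 10⁵ M⁻¹, k = 11.4 M⁻¹ s⁻¹)
    nucleophile + product ⇌ idle adduct, settled at all times (K = 711 M⁻¹)

Monday's flask stands at its ceiling of 40.0%, with 0.0081% of its nucleophile still free, and more time makes no difference. Sunday's flask is still under its 80.0%, and gives 79.9% after 60.0 min. The gap comes mainly from the electrophile charge: Monday's flask with Sunday's electrophile gives 72.2%. A neighbour of Sunday's with 0.016 M of nucleophile has a ceiling of 32.0%, and it gives 32.0%.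

The earlier runs and the new flask stem from a simulated flask for substances that don't exist, noise included.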